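The readings are simulated with made-up constants, noise included.

Start with the easy step: divide what the most concentrated run used by the time it took.

| flask | electrophile | free base | scavenger | gas | remark | time |
|---|---|---|---|---|---|---|
| Monday's | 0.070 M | 2 equiv | 1.2 equiv (fed, over 2.0 h) | 4.1 mM (held) | run made earlier |  |
| Friday's | 0.11 M | 2 equiv | 1.2 equiv (fed, over 2.0 h) | 4.1 mM (held) | run made earlier |  |
| Sunday's | 0.050 M | 4 equiv | 1.2 equiv (fed, over 2.0 h) | 4.1 mM (held) | run made earlier |  |
| flask | 0.050 M | 2.00 equiv | 1.20 equiv (fed, over 2.0 h) | 4.1 mM (held) |  | 15 h |

| run | time / h | electrophile / % | product / % |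
|---|---|---|---|
| Monday's | 4.00 | 67.4 | 34.0 |
| Monday's | 8.00 | 42.7 | 57.2 |
| Monday's | 12.0 | 21.9 | 77.3 |
| Monday's | 15.0 | 11.1 | 86.8 |
| Friday's | 1.33 | 92.1 | 7.1 |
| Friday's | 3.00 | 79.2 | 18.6 |
| Friday's | 6.00 | 62.9 | 36.6 |
| Friday's | 15.0 | 23.5 | 76.9 |
| Sunday's | 4.00 | 58.8 | 39.7 |
| Sunday's | 8.00 | 30.1 | 69.0 |
| Sunday's | 12.0 | 11.7 | 86.9 |
| Sunday's | 15.0 | 5.6 | 93.7 |

(scatter of a reading: 1 percentage point)

- part of the electrophile that has reacted at 15 h
- share of the unused nucleophile that is free and not bound as protonated nucleophile, at 15 h

- acid set free is meant together with its idle adduct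
- at the start none of nucleophile is dissolved
- steps that have been proposed: nucleophile + acid set free <-> protonated nucleophile; electrophile + nucleophile -> acid set free + product; electrophile + acid set free <-> idle adduct; gas <-> nucleophile; acid set free + scavenger -> scavenged by-product; acid set free + free base <-> salt of the base
- the earlier runs do not show how much of nucleophile is bound; that part of a forecast is a guess

By 3.00 h, Friday's run had lost electrophile down to 79.2% of 0.11 M. I call this reading the supply rate, the electrophile consumed per hour while electrophile is plentiful:

S = 7.63 mM/h

Sunday's run, with 2.20 times less electrophile and 4 equiv of free base against Friday's 2 equiv, used 5.15 mM/h by 4.00 h, so the ratio of the two rates, 1.48, is smaller than the ratio of the charges. Read with that difference in base in mind, the rate follows the charge weakly, which points to the gas as the likely rate-limiting step. S then gives a ladder of times for your flask.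

Refill of dissolved nucleophile: 0.538 h

Scavenger feed: 2.0 h

Clearing time of the charge: 6.56 h

Run: 15 h

The refill is shorter than the clearing time, the feed also ends before the clearing time, and the run outlasts that time, so I expect your flask to come close to completion. S fades as electrophile thins, however, so I take Sunday's 94.4% reacted at 15.0 h, the same charge with more base, and lower it slightly. The readings leave the bound nucleophile a guess.

The forecast gave 92% and 90%, holding that “little acid is available to bind nucleophile”. The flask gives 93.4% reacted and 8.49% free.

    nucleophile + acid set free ⇌ protonated nucleophile, settled at all times (K = 1.90 × 10⁵ /M)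
    electrophile + nucleophile → acid set free + product (k = 88.0 /M/h)
    electrophile + acid set free ⇌ idle adduct, settled at all times (K = 6.90 /M)
    gas ⇌ nucleophile, rate k4*(csat - [nucleophile]) (kL = 2.80 /h)
    acid set free + scavenger → scavenged by-product (k = 11.0 /M/h)
    acid set free + free base ⇌ salt of the base, settled at all times (K = 2100 /M)

At 15.0 h, your flask holds [nucleophile] = 0.00330 M against [protonated nucleophile] = 0.0356 M, with 99.3% of the scavenger unused. Its remaining 6.6% of electrophile comes partly from slow gas transfer together with the length of the run: without that slowness the flask reaches 99.5%, and at 150 h it reaches 100%. The neighbour charged with 0.20 M has a clearing time of 26.2 h, and it stands at 59.3% reacted after 15 h, a mean of 7.91 mM/h.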